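Beta and gamma differ by 0.700 equivalents of reagent, and I am asked which species leads in each flask at 5.0 min.

| flask | substrate | reagent | remark | time |
|---|---|---|---|---|
| north | 0.30 M | 3.3 equiv | run made earlier |  |
| west | 0.30 M | 4.3 equiv | run made earlier |  |
| beta | 0.30 M | 2.50 equiv |  | 5.0 min |
| gamma | 0.30 M | 3.20 equiv |  | 5.0 min |

| run | time / min | side product / % | substrate / % | target / % | intermediate / % |
|---|---|---|---|---|---|
| north | 0.200 | 0.7 | 54.6 | 0.1 | 43.9 |
| north | 0.500 | 5.3 | 24.3 | 0.7 | 68.9 |
| north | 1.00 | 12.6 | 7.9 | 0.6 | 79.4 |
| north | 1.50 | 20.6 | 1.9 | 0.8 | 76.3 |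
| north | 2.00 | 27.7 | 0.3 | 1.7 | 68.2 |
| north | 3.00 | 39.2 | 0.5 | 0.9 | 60.2 |
| north | 4.00 | 48.2 | 0 | 1.0 | 50.5 |
| west | 0.200 | 2.3 | 44.9 | 0 | 52.5 |
| west | 0.500 | 9.0 | 15.9 | 0.3 | 74.3 |
| west | 1.00 | 19.5 | 3.3 | 1.3 | 75.8 |
| west | 1.50 | 29.5 | 0.8 | 1.3 | 68.5 |
| west | 2.00 | 38.2 | 0.2 | 1.3 | 61.0 |
| west | 3.00 | 52.7 | 0.3 | 0.5 | 47.5 |
| west | 4.00 | 62.0 | 0 | 0.5 | 36.4 |

(readings scatter by 0.5 percentage points)

- which of these there is most of at the end, counted by the substrate in it, beta (target / side product / substrate / intermediate)
- which of these there is most of at the end, counted by the substrate in it, gamma (target / side product / substrate / intermediate)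
- how much there is at the end of the one of these that leads, in percent of the substrate charged: beta
- how much there is at the end of the one of these that leads, in percent of the substrate charged: gamma

- the numbers in the tables scatter with a standard deviation of 0.5 percentage points
- reactions considered so far: substrate + reagent -> intermediate; reagent + intermediate -> side product; substrate + reagent -> target

West carries 1.30 times the reagent of north, yet from 1.50 min to 4.00 min, with substrate down to 0.8% in west and 1.9% in north, the intermediate fades at 0.253 min⁻¹ in west against 0.165 min⁻¹ in north, a ratio of 1.53. The charge is the wrong number to compare. Each substrate spends one reagent on becoming intermediate and each side product takes one more, so free reagent in equivalents is the charge, less one, less the fraction of side product. Averaged over that window, c(reagent) is 0.853 M in west and 0.587 M in north, a ratio of 1.45, and the puzzle clears. The decay is pseudo-first-order in that mean. Dividing gives 0.297 M⁻¹ min⁻¹ and 0.281 M⁻¹ min⁻¹, and their mean is my fading constant, the fall of ln(intermediate) per minute per molar of free reagent: 0.289 M⁻¹ min⁻¹.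

I start the clock at 0.500 min, when north holds 24.3% substrate, which leaves 4.50 min. Mean c(reagent) then comes to 0.384 M in beta and 0.574 M in gamma. So I reckon intermediate at 60.7% in beta and 47.4% in gamma, where side product leads.

The forecast, reached by “Integrating by hand to 5 min”, names intermediate at 58% (55% to 62%) in beta and side product at 54% (51% to 57%) in gamma. For beta it stands lower than my reckoning.

The flasks give intermediate at 58.2% in beta and side product at 54.3% in gamma.

    substrate + reagent → intermediate (k = 3.30 M⁻¹ min⁻¹)
    reagent + intermediate → side product (k = 0.300 M⁻¹ min⁻¹)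
    substrate + reagent → target (k = 0.0320 M⁻¹ min⁻¹)

The gap in intermediate between the two flasks is mainly the difference in equivalents of reagent: with beta's charge, gamma's 44.8% moves to 58.2%. From gamma's 66.0% at 2.50 min, with mean c(reagent) 0.530 M, the fading constant gives 45.0% at 5.00 min. In a neighbour of gamma charged with 8.00 equiv of reagent, mean c(reagent) is 1.96 M, so the constant gives 7.82% of intermediate, and that flask holds 6.17%.

The runs were generated by integration with made-up constants, noise included.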